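The runs were computed with constants of no real substance, and the scatter is random.

I chose the leaner charge for the next 3.0 h run, birch rather than oak, since I wanted complex with one exchanged in hand at the end and the earlier runs showed it falling late on.

all flasks: starting complex 0.072 M

| charge | incoming ligand | remark | time |
|---|---|---|---|
| midnight | 0.16 M | run made earlier |  |
| dusk | 0.40 M | run made earlier |  |
| birch | 0.140 M |  | 3.0 h |
| oak | 0.290 M |  | 3.0 h |

- midnight (time / h: complex with one exchanged / %): 0.250: 18; 0.500: 28; 1.33: 27; 3.00: 21
- dusk (time / h: complex with one exchanged / %): 0.417: 30; 1.00: 19; 2.00: 14; 3.00: 9

(each reading ± 1.5 percentage points)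

- which of the two there is more of at the end, birch (complex with one exchanged / over-reaction product)
- which of the two there is more of at the end, oak (complex with one exchanged / over-reaction product)
- how much complex with one exchanged is there at the end, in percent of the starting complex charged: birch
- how much complex with one exchanged is there at the end, in percent of the starting complex charged: oak

In the midnight and dusk runs complex with one exchanged rose and then fell, so I looked for the crossing, where using it up overtakes making it. Dusk at 1.00 h stood at 0.400 M·h of what I called exposure, the charged [incoming ligand] multiplied by the time. On that scale the two runs could be read together: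

| Run and time | Exposure | Complex with one exchanged |
|---|---|---|
| midnight, 0.500 h | 0.0800 M·h | 28% |
| dusk, 0.417 h | 0.167 M·h | 30% |
| midnight, 1.33 h | 0.213 M·h | 27% |
| dusk, 1.00 h | 0.400 M·h | 19% |
| midnight, 3.00 h | 0.480 M·h | 21% |
| dusk, 2.00 h | 0.800 M·h | 14% |
| dusk, 3.00 h | 1.20 M·h | 9% |

The highest reading of each run lay at or below 0.167 M·h, so I read the crossing near there, with a scatter of 1.5 percentage points on each reading. Birch reaches 0.420 M·h and oak 0.870 M·h, both beyond it, and oak has twice the exposure of birch. So I expected oak further down the falling side, and I chose birch.

My forecast was 23% for birch and 13% for oak, with over-reaction product the larger in birch and over-reaction product the larger in oak. Its ground: “Plotting the intermediate against time × ligand concentration puts both runs on nearly one curve”.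

Birch gave 19.6% of complex with one exchanged against 28.3% of over-reaction product. Oak gave 11.8% against 49.5%.

    starting complex + incoming ligand ⇌ leaving ligand + complex with one exchanged (K = 0.890, k = 0.120 /M/min)
    complex with one exchanged + incoming ligand ⇌ leaving ligand + complex with two exchanged (K = 1.80, k = 0.0530 /M/min)
    2 incoming ligand → homo dimer (k = 0.0190 /M/min)
    complex with one exchanged + incoming ligand → over-reaction product (k = 0.110 /M/min)

Birch held 7.8 points more complex with one exchanged than oak. Oak ended on the falling side: at 3.00 h, each step taken net, it made that complex at 0.434 of the rate at which it used it up. The neighbouring flask was oak read at 80 min, which gives an exposure of 0.387 M·h. That is past the crossing and close to dusk at 1.00 h, which read 19%. The neighbouring flask held 21.2%.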